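Ring B (C5–C6–C7–C8–C9–C10) is cut at C6–C7 and C9–C10 into two allyl triads: C6–C5–C10, which belongs to ring A, and C7–C8–C9. The key step joins them in one flask. SnCl4 ionises a monocyclic allylic pivalate. C7, the γ-carbon of a senecioate silyl dienolate, captures C6. A proton then converts the C5=C10 alkene into the C10 cation, which C9 closes. The step exploits that C6 and C10 are the two termini of one allyl cation centred on C5, and that equatorial oxygens at C2 and C3 of ring A dictate the fold. The precursor is a trans-dibenzoate built from 2,6-dimethylphenol. The ketone, aryl ether and angelate come last.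

Key step: step 7

Remark on the chemistry: drimane numbering is used throughout. Ring A is C1–C5 and C10, ring B is C5–C10, C11 is the carbon on C9, and C12 is the methyl on C8. Dienolate 11 is assumed to be an E/Z mixture at the ketene acetal, which has no consequence.

Step 1
Reactants: 1 2,6-dimethylphenol
Product: 3 2,6,6-trimethylcyclohexa-2,4-dien-1-one, via lithium phenolate 2 (not isolated)
Conditions: n-BuLi, toluene, 0 °C; MeI, 120 °C (sealed tube)
Reagents that add atoms: methyl iodide (CI)
Why: Alkylative dearomatisation, in which the tight lithium phenolate ion pair in toluene is C-methylated at a substituted ortho carbon, should give the blocked dienone that already carries C4 (gem-dimethyl), C5 (C=O) and C10 (methyl) of ring A without forming a stereocentre.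

Step 2
Reactants: 3 2,6,6-trimethylcyclohexa-2,4-dien-1-one
Product: 4 (1S,6R)-2,2,4-trimethyl-7-oxabicyclo[4.1.0]hept-4-en-3-one
Conditions: (R,R)-Mn(III)(salen)Cl (5 mol %), mCPBA, NMO, CH2Cl2, −78 °C
Reagents that add atoms: 3-chloroperoxybenzoic acid (OOC(=O)c1cccc(Cl)c1)
Why: In this Jacobsen–Katsuki epoxidation the distal cis-alkene C2=C3, flanked by CMe2 and a conjugating vinyl group as in 2,2-dimethylchromenes, should react before the electron-poor α-methyl enone alkene, and the (R,R) ligand should select the face that sets C3 as S.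

Step 3
Reactants: 4 (1S,6R)-2,2,4-trimethyl-7-oxabicyclo[4.1.0]hept-4-en-3-one
Product: 6 (4S,5S)-4,5-bis(benzoyloxy)-2,6,6-trimethylcyclohex-2-en-1-one, via hydroxy benzoate 5 (not isolated)
Conditions: PhCO2H, (PhCO)2O, Sc(OTf)3 (5 mol %), CH2Cl2–MeCN, −20 °C to rt
Reagents that add atoms: benzoic acid (OC(=O)c1ccccc1); benzoic anhydride (O=C(OC(=O)c1ccccc1)c1ccccc1)
Why: Lewis-acid-catalysed anti (SN2) epoxide opening occurs at the allylic C2 because C3 is neopentyl, so inversion at C2 gives the trans-2,3-dioxygen pattern, and Sc(OTf)3-catalysed acylation caps the hindered C3–OH in the same flask.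

Step 4
Reactants: 6 (4S,5S)-4,5-bis(benzoyloxy)-2,6,6-trimethylcyclohex-2-en-1-one
Product: 8 (4S,5S)-4,5-bis(benzoyloxy)-2,6,6-trimethylcyclohex-1-en-1-yl triflate, via lithium enolate 7 (not isolated)
Conditions: L-Selectride (1.05 equiv), THF, −78 °C; PhNTf2, −78 to 0 °C
Reagents that add atoms: N-phenylbis(trifluoromethanesulfonimide) (O=S(=O)(N(c1ccccc1)S(=O)(=O)C(F)(F)F)C(F)(F)F)
Why: Conjugate hydride reduction, with 1,2-attack blocked by CMe2 and the α-methyl group, gives the C5=C10 enolate regiospecifically, and O-triflation fixes it as the tetrasubstituted enol triflate while the non-enolisable benzoates survive at low temperature.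

Step 5
Reactants: 8 (4S,5S)-4,5-bis(benzoyloxy)-2,6,6-trimethylcyclohex-1-en-1-yl triflate
Product: 9 [(4S,5S)-4,5-bis(benzoyloxy)-2,6,6-trimethylcyclohex-1-en-1-yl]methyl pivalate
Conditions: ICH2OPiv, Zn dust, THF, rt; then 8, Pd(dppf)Cl2 (5 mol %), LiCl, THF–NMP, 50 °C
Reagents that add atoms: iodomethyl pivalate (CC(C)(C)C(=O)OCI)
Why: Negishi cross-coupling of the alkenyl triflate with (pivaloyloxymethyl)zinc iodide installs C6 directly as an ionisable allylic ester and leaves the remote stereocentres untouched.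

Step 6
Reactants: 10 methyl 3-methylbut-2-enoate
Product: 11 1-methoxy-3-methyl-1-(trimethylsilyloxy)buta-1,3-diene
Conditions: LDA, THF, −78 °C; TMSCl, −78 °C to rt
Reagents that add atoms: chlorotrimethylsilane (C[Si](C)(C)Cl)
Why: γ-Deprotonation of the senecioate and O-silylation of the dienolate give the vinylogous silyl ketene acetal that carries C7, C8 (with C12), C9 and C11.

Step 7
Reactants: 9 [(4S,5S)-4,5-bis(benzoyloxy)-2,6,6-trimethylcyclohex-1-en-1-yl]methyl pivalate; 11 1-methoxy-3-methyl-1-(trimethylsilyloxy)buta-1,3-diene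
Product: 13 methyl (2S,3S,5S,9R,10R)-2,3-bis(benzoyloxy)drim-7-en-11-oate, via monocyclic (E)-enoate 12 (not isolated)
Conditions: SnCl4 (2.5 equiv), 11 (1.5 equiv), CH2Cl2, −78 °C; then MeOH (1.5 equiv), −78 to −10 °C
Reagents that add atoms: none
Why: SnCl4 ionises the pivalate to the allyl cation C6–C5–C10, which the dienolate captures through its γ-carbon C7 at the primary terminus C6 (SN1-type vinylogous Mukaiyama alkylation) to give enoate 12 with a tetrasubstituted C5=C10 alkene; SnCl4·MeOH then protonates C5, C9 of the enoate attacks the tertiary C10 cation and C7 loses a proton, which is the acid cyclisation known for monocyclofarnesic esters. Ring B closes 6-endo-trig at the C8=C9 alkene through a chair-like transition state. C10 is controlled by the ring A chair that keeps the C2 and C3 benzoates equatorial, because the other fold puts the C2 benzoate syn-axial to the C4 and C10 methyl groups. C5 is set by reversible protonation, since only the epimer with an equatorial side chain lets C9 reach the non-planar C10 cation from the equatorial side, away from the axial C4 methyl, which gives the trans fusion; C9 follows from the E geometry of C8=C9, which places the ester equatorial. The step needs γ- over α-attack and C6 over C10 attack, both secured by the contrast between CH2 termini and substituted carbons, and Δ7 over Δ8 proton loss, favoured because the axial C7–H aligns with the empty C8 orbital while C9–H is deactivated by the ester.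

Step 8
Reactants: 13 methyl (2S,3S,5S,9R,10R)-2,3-bis(benzoyloxy)drim-7-en-11-oate
Product: 14 (2S,3S,5S,9R,10R)-drim-7-ene-2,3,11-triol
Conditions: LiAlH4, Et2O, 0 °C to rt
Reagents that add atoms: none
Why: Global ester reduction with LiAlH4 turns the C11 ester into the primary alcohol and removes both benzoates in one operation without touching the isolated trisubstituted alkene or any stereocentre.

Step 9
Reactants: 14 (2S,3S,5S,9R,10R)-drim-7-ene-2,3,11-triol; 15 7-hydroxycoumarin (umbelliferone)
Product: 16 7-{[(2S,3S,5S,9R,10R)-2,3-dihydroxydrim-7-en-11-yl]oxy}coumarin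
Conditions: PPh3, DIAD, THF, 0 °C to rt
Reagents that add atoms: none
Why: In this Mitsunobu etherification only the primary C11–OH can be displaced, because SN2 at C2 would need an axial approach past the syn-axial C4 and C10 methyl groups and C3 is neopentyl.

Step 10
Reactants: 16 7-{[(2S,3S,5S,9R,10R)-2,3-dihydroxydrim-7-en-11-yl]oxy}coumarin
Product: 17 7-{[(3S,5S,9R,10R)-3-hydroxy-2-oxodrim-7-en-11-yl]oxy}coumarin
Conditions: Dess–Martin periodinane (1.05 equiv), CH2Cl2, 0 °C
Reagents that add atoms: none
Why: Dess–Martin oxidation with one equivalent should take the C2–OH, which is flanked by a CH2 group, before the neopentyl C3–OH because ligand exchange at iodine is sterically governed, and the neutral medium should leave the enolisable C3 centre intact.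

Step 11
Reactants: 17 7-{[(3S,5S,9R,10R)-3-hydroxy-2-oxodrim-7-en-11-yl]oxy}coumarin; 18 angelic acid
Product: 20 7-{[(3S,5S,9R,10R)-3-(angeloyloxy)-2-oxodrim-7-en-11-yl]oxy}coumarin (CNP0111364.1), via mixed anhydride 19 (not isolated)
Conditions: 18, 2,4,6-trichlorobenzoyl chloride, Et3N, toluene, rt; then 17, toluene, 80 °C
Reagents that add atoms: none
Why: Yamaguchi-type mixed-anhydride esterification run without a nucleophilic amine catalyst acylates hindered secondary alcohols, keeps the Z geometry of the angelate, and retains configuration at C3 because only the O–H bond is broken.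

Compound list
1 | 2,6-dimethylphenol | Cc1cccc(C)c1O | starting material
2 | lithium 2,6-dimethylphenolate | [Li+].Cc1cccc(C)c1[O-] | intermediate
3 | 2,6,6-trimethylcyclohexa-2,4-dien-1-one | CC1=CC=CC(C)(C)C1=O | intermediate
4 | (1S,6R)-2,2,4-trimethyl-7-oxabicyclo[4.1.0]hept-4-en-3-one | CC1=C[C@H]2O[C@H]2C(C)(C)C1=O | intermediate
5 | (4S,5S)-4-(benzoyloxy)-5-hydroxy-2,6,6-trimethylcyclohex-2-en-1-one | O[C@@H]1[C@@H](OC(=O)c2ccccc2)C=C(C)C(=O)C1(C)C | intermediate
6 | (4S,5S)-4,5-bis(benzoyloxy)-2,6,6-trimethylcyclohex-2-en-1-one | O=C(c1ccccc1)O[C@@H]2[C@@H](OC(=O)c3ccccc3)C=C(C)C(=O)C2(C)C | intermediate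
7 | lithium (4S,5S)-4,5-bis(benzoyloxy)-2,6,6-trimethylcyclohex-1-en-1-olate | [Li+].O=C(c1ccccc1)O[C@@H]2[C@@H](OC(=O)c3ccccc3)CC(C)=C([O-])C2(C)C | intermediate
8 | (4S,5S)-4,5-bis(benzoyloxy)-2,6,6-trimethylcyclohex-1-en-1-yl triflate | O=C(c1ccccc1)O[C@@H]2[C@@H](OC(=O)c3ccccc3)CC(C)=C(OS(=O)(=O)C(F)(F)F)C2(C)C | intermediate
9 | [(4S,5S)-4,5-bis(benzoyloxy)-2,6,6-trimethylcyclohex-1-en-1-yl]methyl pivalate | O=C(c1ccccc1)O[C@@H]2[C@@H](OC(=O)c3ccccc3)CC(C)=C(COC(=O)C(C)(C)C)C2(C)C | intermediate
10 | methyl 3-methylbut-2-enoate | COC(=O)C=C(C)C | starting material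
11 | 1-methoxy-3-methyl-1-(trimethylsilyloxy)buta-1,3-diene (E/Z mixture at the ketene acetal) | COC(O[Si](C)(C)C)=CC(C)=C | intermediate
12 | methyl (2E)-5-[(4S,5S)-4,5-bis(benzoyloxy)-2,6,6-trimethylcyclohex-1-en-1-yl]-3-methylpent-2-enoate | O=C(c1ccccc1)O[C@@H]2[C@@H](OC(=O)c3ccccc3)CC(C)=C(CC/C(C)=C/C(=O)OC)C2(C)C | intermediate
13 | methyl (2S,3S,5S,9R,10R)-2,3-bis(benzoyloxy)drim-7-en-11-oate (trans-decalin; both benzoates and the ester equatorial) | O=C(c1ccccc1)O[C@@H]2[C@@H](OC(=O)c3ccccc3)C[C@@]4(C)[C@H](C(=O)OC)C(C)=CC[C@@H]4C2(C)C | intermediate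
14 | (2S,3S,5S,9R,10R)-drim-7-ene-2,3,11-triol | O[C@@H]1[C@@H](O)C[C@@]2(C)[C@H](CO)C(C)=CC[C@@H]2C1(C)C | intermediate
15 | 7-hydroxycoumarin (umbelliferone) | Oc1ccc2ccc(=O)oc2c1 | starting material
16 | 7-{[(2S,3S,5S,9R,10R)-2,3-dihydroxydrim-7-en-11-yl]oxy}coumarin | O[C@@H]1[C@@H](O)C[C@@]2(C)[C@H](COc3ccc4ccc(=O)oc4c3)C(C)=CC[C@@H]2C1(C)C | intermediate
17 | 7-{[(3S,5S,9R,10R)-3-hydroxy-2-oxodrim-7-en-11-yl]oxy}coumarin | O[C@@H]1C(=O)C[C@@]2(C)[C@H](COc3ccc4ccc(=O)oc4c3)C(C)=CC[C@@H]2C1(C)C | intermediate
18 | angelic acid, (Z)-2-methylbut-2-enoic acid | C/C=C(/C)C(=O)O | starting material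
19 | angelic 2,4,6-trichlorobenzoic anhydride | C/C=C(/C)C(=O)OC(=O)c1c(Cl)cc(Cl)cc1Cl | intermediate
20 | 7-{[(3S,5S,9R,10R)-3-(angeloyloxy)-2-oxodrim-7-en-11-yl]oxy}coumarin (CNP0111364.1) | C/C=C(/C)C(=O)O[C@@H]1C(=O)C[C@@]2(C)[C@H](COc3ccc4ccc(=O)oc4c3)C(C)=CC[C@@H]2C1(C)C | target

Total step count: 11. Longest linear sequence: 10 steps (steps 1–5 and 7–11).

Steps most likely to fail

Step 7.
- **What may go wrong:** The alkylation may show poor γ/α or E/Z control. The allyl cation may lose a proton to give ring dienes. The cyclisation may stall at the open-chain stage or lose the final proton towards the Δ8 isomers.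
- **Fallback:** It sets out from 9 and returns at 13, and it uncouples the two bond formations. C6–C7 is made alone with 11 under ZnBr2 catalysis, which is too weak an acid to cyclise. Enoate 12 is isolated and freed from its Z isomer by chromatography. C9–C10 is then closed in a separate superacid cyclisation (ClSO3H, 2-nitropropane, −78 °C). No compound outside the list is made (F0).

Step 5.
- **What may go wrong:** Oxidative addition and transmetalation may be slow at the tetrasubstituted triflate next to CMe2, and the α-acyloxy organozinc may decompose like a carbenoid.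
- **Fallback:** It sets out from 8 and returns at 9. A Stille hydroxymethylation with (tributylstannyl)methanol (Pd(PPh3)4, LiCl, dioxane) should give [(4S,5S)-4,5-bis(benzoyloxy)-2,6,6-trimethylcyclohex-1-en-1-yl]methanol F1. This alcohol is acylated with pivaloyl chloride and pyridine to give 9.

Step 10.
- **What may go wrong:** Site selectivity between the two secondary hydroxyl groups may be poor, and over-oxidation to the diosphenol may follow.
- **Fallback:** It sets out from 16 and returns at 20, and it replaces reagent control by protecting-group control.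
  - TBSCl and imidazole silylate the less hindered C2–OH to give the 2-O-TBS ether F2.
  - Mixed-anhydride angeloylation of the remaining C3–OH gives the 3-angelate 2-O-TBS ether F3.
  - HF·pyridine frees the 3-angelate 2-alcohol F4.
  - Dess–Martin oxidation of its only free hydroxyl group gives 20.

Further compounds
F0 | step 7 | none | none
F1 | step 5 | [(4S,5S)-4,5-bis(benzoyloxy)-2,6,6-trimethylcyclohex-1-en-1-yl]methanol | O=C(c1ccccc1)O[C@@H]2[C@@H](OC(=O)c3ccccc3)CC(C)=C(CO)C2(C)C
F2 | step 10 | 7-{[(2S,3S,5S,9R,10R)-2-(tert-butyldimethylsilyloxy)-3-hydroxydrim-7-en-11-yl]oxy}coumarin | O[C@@H]1[C@@H](O[Si](C)(C)C(C)(C)C)C[C@@]2(C)[C@H](COc3ccc4ccc(=O)oc4c3)C(C)=CC[C@@H]2C1(C)C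
F3 | step 10 | 7-{[(2S,3S,5S,9R,10R)-3-(angeloyloxy)-2-(tert-butyldimethylsilyloxy)drim-7-en-11-yl]oxy}coumarin | C/C=C(/C)C(=O)O[C@@H]1[C@@H](O[Si](C)(C)C(C)(C)C)C[C@@]2(C)[C@H](COc3ccc4ccc(=O)oc4c3)C(C)=CC[C@@H]2C1(C)C
F4 | step 10 | 7-{[(2S,3S,5S,9R,10R)-3-(angeloyloxy)-2-hydroxydrim-7-en-11-yl]oxy}coumarin | C/C=C(/C)C(=O)O[C@@H]1[C@@H](O)C[C@@]2(C)[C@H](COc3ccc4ccc(=O)oc4c3)C(C)=CC[C@@H]2C1(C)C
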